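The amounts in the flask are those of the dawn run except D, which drops from 5.6 equiv to 4.00 equiv, so the quick number asked for can be built on dawn.

all flasks: J 0.50 M; Q 0.91 mM
- dawn: D 5.6 equiv; X 0.2 mol%; run made earlier
- winter: D 4 equiv; X 0.4 mol%; run made earlier
- flask: D 4.00 equiv; X 0.2 mol%

| run | time / min | L / % |
|---|---|---|
| dawn | 6.00 | 7.5 |
| dawn | 10.0 | 11.8 |
| dawn | 20.0 | 21.5 |
| dawn | 40.0 | 34.7 |
| dawn | 80.0 | 49.1 |
| winter | 15.0 | 34.4 |
| winter | 30.0 | 51.8 |
| winter | 40.0 | 59.8 |
| winter | 60.0 | 67.8 |
| winter | 80.0 | 73.2 |

(standard deviation of a reading: 0.5 percentage points)

* apparent order in D when 50% of the J are converted (percent change of the rate of making L for one percent more D charged)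
* apparent order in X when 50% of the J are converted (percent change of the rate of making L for one percent more X charged)



Let s be the rate of making L over [J], the pseudo-first-order constant of the moment. In dawn it falls with clock time, as a reading with the stated scatter:

s from 20.0 min to 40.0 min: 0.00921 min⁻¹

s from 40.0 min to 80.0 min: 0.00623 min⁻¹

fading rate between the midpoints, φ: 0.0130 min⁻¹

Assume s is proportional to D and fades by the clock. One percent more D then brings 50% conversion earlier by one percent of T = ln(2)/s, and the earlier moment stands higher by φ times that shift. The apparent order in D is therefore 1 + N, with N = φT and s taken at that moment. The same holds for X if s is proportional to X and the fading ignores X.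

For the flask, as an estimate, dawn's last s, scaled by the D charged, stands in for the s at 50% conversion:

s: 0.00445 min⁻¹

T: 156 min

N = φT = 2.03, the age lever: the fading rate times the time 50% conversion would take at the pace of that moment.

This reckoning puts both orders near 3.03.

The forecast gives 0.7 in D and 2.1 in X, lower than this reckoning, holding that “a slower run has aged longer, which roughly doubles the apparent orders”.

The flask gives 2.7 in D and 2.9 in X.

    X + Q ⇌ Z, settled at all times (K = 7800 M⁻¹)
    X ⇌ G (K = 27.0, k = 0.0230 min⁻¹)
    J + D + X → X + L (k = 15.0 M⁻² min⁻¹)

The flask reaches 50% at 2.46 h, and its order in D puts the age lever at 1.70, less than the 2.03 reckoned. Part of that lever comes from the reaction of X to G, both ways: the same flask without it has an order in D of 1.1, a lever of 0.100. With it, X in the flask falls from 31.1% of the catalyst charged at 0.100 h to 16.7% at 1.00 h, while G climbs from 4.47% to 31.7%.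

The readings come from a simulation with made-up constants; scatter was added.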